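Take the charges, the readings and the two questions first.

in all of them: precatalyst 0.1 mol%

| run | starting material | second substrate | coupling partner | remark |
|---|---|---|---|---|
| noon | 19 mM | 0.67 equiv | 0.90 equiv | run made earlier |
| winter | 19 mM | 1.5 equiv | 0.90 equiv | run made earlier |
| dusk | 9.5 mM | 1 equiv | 0.90 equiv | run made earlier |
| flask | 19 mM | 1.00 equiv | 0.900 equiv |  |

| run | time / min | target / % |
|---|---|---|
| noon | 0.833 | 10 |
| noon | 2.50 | 46 |
| noon | 4.00 | 64 |
| noon | 6.00 | 77 |
| noon | 10.0 | 78 |
| winter | 2.00 | 25 |
| winter | 4.00 | 54 |
| winter | 6.00 | 66 |
| winter | 8.00 | 67 |
| winter | 10.0 | 68 |
| dusk | 0.833 | 5 |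
| dusk | 1.33 | 7 |
| dusk | 2.50 | 20 |
| dusk | 5.00 | 51 |
| dusk | 10.0 | 71 |

(each reading ± 1.5 percentage points)

* factor on the rate of making target when 5.0% of the starting material are converted if second substrate is charged twice over
* factor on the rate when 5.0% of the starting material are converted if precatalyst is charged at 1 mol% instead

Is the working catalyst still growing at the start? In the dusk run, target goes from 7% at 1.33 min to 20% at 2.50 min. As a reading, that is time to the power 1.66, above 1, so I read an induction period.

Suppose active catalyst rises in step with time while the reagents stay near their charges. Then target rises with time squared and the rate with time. For 1 mol% against 0.1 mol% in the flask, I reckon 3.16. This is the root factor: the square root of the factor on activity, which gives the change of rate at fixed conversion under that supposition.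

Does second substrate act as such a factor? At 4.00 min, the winter run holds 54% and the noon run 64%, less with more second substrate. So I let c(second substrate) compete with c(starting material) at equal weight, the forecast's weight. Doubling the charge then gives an activity factor of 0.661, and its root is 0.813.

The forecast says 0.77 and 3.8, with the ground “Early rates are low, which indicates first-order precatalyst activation”. My figures differ from both: 0.813 is higher and 3.16 is lower.

The simulation gives 0.840 and 3.36, so the forecast holds on both.

    second substrate + free catalyst ⇌ catalyst intermediate B (K = 120 /M, k = 15000 /M/min)
    coupling partner + catalyst intermediate B → free catalyst + second product (k = 19000 /M/min)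
    starting material + free catalyst ⇌ catalyst intermediate A (K = 89.0 /M, k = 64000 /M/min)
    coupling partner + catalyst intermediate A → free catalyst + target (k = 3.80 × 10⁵ /M/min)
    precatalyst → free catalyst (k = 0.380 /min)

The flask reaches 5.0% at 0.699 min, and at 1.20 min it still holds 63.4% of its catalyst as precatalyst. The root factor puts the same conversion in the 1 mol% flask at 0.221 min. At that reckoned time, the first-order step comes to 8.06% of the precatalyst released. At that conversion in the 1 mol% flask, free catalyst stands at 4.29% of the catalyst.

Readings and results were computed from invented constants, noise included.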